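**Retrosynthetic overview**

1. The target comes from double MOM removal of an isoflavone that is assembled by Suzuki–Miyaura union of ring C (chromone C3) with ring B, from a 3-iodochromone (rings A and C) and a chromenyl boronate (rings B and D).
2. Ring D (the dimethylpyran: O1, C2, C3, C4, C4a, C8a of the chromene unit) is closed on ring B by forging the C3=C4 olefin. This is a ruthenium-vinylidene-mediated decarbonylative cyclisation of a salicylaldehyde 1,1-dimethylpropargyl ether: the formyl carbon becomes C4, the internal alkyne carbon becomes C3, and the terminal alkyne carbon leaves as CO.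
3. Enabling feature: the ether oxygen O1 sits on C8a of ring B, and both neighbours of C8a are substituted (C4a carries C4, C8 carries OMe), so the propargyl ether cannot take the usual thermal Claisen exit. C4 and C3 stand 1,6 to each other across O1 and the quaternary C2, which has no hydrogen and carries the gem-dimethyl group that favours closure.
4. The aldehyde comes from ortho-formylation between the two oxygens of a bromophenol, itself made by propargylation and Baeyer–Villiger oxidation of 2-bromo-5-hydroxy-4-methoxybenzaldehyde. The bromine first blocks the wrong ortho site and then becomes the coupling handle at C6.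
5. Ring order: ring B is bought and ring D is made by the key step; ring A is bought and ring C is made by enaminone iodocyclisation; the two halves are joined last.

Key step: step 4

Remark on the chemistry: the target has no stereocenter and its only olefin geometry (C3=C4) is fixed by the ring, so no step needs stereocontrol; atom numbers for rings B and D are those of the 2H-chromene unit (O1, C2, C3, C4, C4a, C5 to C8, C8a).

**Route**

Step 1
Reactants: 1 2-bromo-5-hydroxy-4-methoxybenzaldehyde
Product: 2 2-bromo-4-methoxy-5-[(2-methylbut-3-yn-2-yl)oxy]benzaldehyde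
Conditions: 3-chloro-3-methylbut-1-yne, K2CO3, KI (cat.), CuI (cat.), acetone, 55 °C
Reagents that add atoms: 3-chloro-3-methylbut-1-yne, CC(C)(Cl)C#C
Why: Copper-assisted Williamson-type O-alkylation of the single free phenol with the tertiary propargylic chloride is the standard entry to aryl 1,1-dimethylpropargyl ethers, and at 55 °C the ether should not enter the propargyl Claisen manifold.

Step 2
Reactants: 2 2-bromo-4-methoxy-5-[(2-methylbut-3-yn-2-yl)oxy]benzaldehyde
Product: 4 2-bromo-4-methoxy-5-[(2-methylbut-3-yn-2-yl)oxy]phenol, via aryl formate 3 (not isolated)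
Conditions: mCPBA, CH2Cl2, 0 °C to rt; aq. Na2S2O3/NaHCO3 wash; then K2CO3 (cat.), MeOH, rt
Reagents that add atoms: mCPBA (3-chloroperoxybenzoic acid), O=C(OO)c1cccc(Cl)c1
Why: In this Baeyer–Villiger (Dakin-type) oxidation the electron-rich aryl group (para-methoxy) should migrate in preference to hydrogen to give formate 3, whose methanolysis unveils the phenol that becomes the C5 hydroxyl, while the terminal alkyne is inert to the peracid.

Step 3
Reactants: 4 2-bromo-4-methoxy-5-[(2-methylbut-3-yn-2-yl)oxy]phenol
Product: 6 3-bromo-2-hydroxy-5-methoxy-6-[(2-methylbut-3-yn-2-yl)oxy]benzaldehyde, via salicyl alcohol 5 (not isolated)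
Conditions: MgCl2, Et3N, paraformaldehyde, THF, 65 °C; then aq. HCl (1 M) work-up
Reagents that add atoms: paraformaldehyde (as formaldehyde), C=O
Why: Magnesium-mediated ortho-formylation (Casiraghi–Skattebøl type) delivers formaldehyde only ortho to the phenoxide oxygen through a chelated magnesium phenoxide, the bromine blocks the other ortho site so that only the carbon between the two oxygens can react, and salicyl alcohol 5 is oxidised in the flask by hydride transfer to a second formaldehyde.

Step 4
Reactants: 6 3-bromo-2-hydroxy-5-methoxy-6-[(2-methylbut-3-yn-2-yl)oxy]benzaldehyde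
Product: 9 6-bromo-8-methoxy-2,2-dimethyl-2H-chromen-5-ol, via ruthenium vinylidene 7 (not isolated), via chromene-3-acyl ruthenium 8 (not isolated)
Conditions: [CpRu(MeCN)3]PF6 (10 mol %), AcOH, 90 °C, argon purge
Reagents that add atoms: none
Why: Proposed new method: the cationic CpRu fragment is expected to isomerise the terminal alkyne of 6 to ruthenium vinylidene 7, acetic acid then adds to the electrophilic metal-bound carbon to give an acyl ruthenium whose enol carbon is the former internal alkyne carbon C3, this now nucleophilic C3 attacks the hydrogen-bond-activated formyl carbon C4 in an aldol condensation to give the cyclic unsaturated acyl ruthenium 8, and 8 extrudes CO and is protonated by acetic acid to release 9 and the catalyst. The closest known reaction type is the ruthenium-vinylidene-mediated decarbonylative cyclisation of terminal 5- and 6-alkynals to cyclopentenes and cyclohexenes with the same catalyst in acetic acid, and the extension proposed here is to an aryl aldehyde partner and to a propargylic carbon that is quaternary and oxygen-bound. Ring D is closed in a 6-(enolexo)-exo-trig aldol mode that the gem-dimethyl group at C2 favours, the cis geometry of C3=C4 is imposed by the ring, and no stereocenter is formed. The step needs chemoselectivity for acetic acid addition to the vinylidene over loss of the aryloxide from the propargylic carbon (allenylidene formation) and over thermal propargyl Claisen chemistry: the phosphine-free electron-poor metal in neat acetic acid should favour the first, and the substituents on both C4a and C8 shut off the second. Site selectivity is secured by the substrate because C2 bears no hydrogen, so only C3 can become the enol carbon, and C4 is the only electrophile within reach of a six-membered closure.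

Step 5
Reactants: 9 6-bromo-8-methoxy-2,2-dimethyl-2H-chromen-5-ol
Product: 10 6-bromo-8-methoxy-5-(methoxymethoxy)-2,2-dimethyl-2H-chromene
Conditions: NaH, MOMCl, THF/DMF, 0 °C to rt
Reagents that add atoms: chloromethyl methyl ether (MOMCl), COCCl
Why: Williamson etherification of the sodium phenoxide with MOMCl masks the acidic hydroxyl ahead of the halogen-lithium exchange and installs a group that leaves together with the ring A protection in the last step.

Step 6
Reactants: 10 6-bromo-8-methoxy-5-(methoxymethoxy)-2,2-dimethyl-2H-chromene
Product: 12 2-[8-methoxy-5-(methoxymethoxy)-2,2-dimethyl-2H-chromen-6-yl]-4,4,5,5-tetramethyl-1,3,2-dioxaborolane, via aryllithium 11 (not isolated)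
Conditions: n-BuLi, THF, −78 °C; then 2-isopropoxy-4,4,5,5-tetramethyl-1,3,2-dioxaborolane, −78 °C to rt
Reagents that add atoms: 2-isopropoxy-4,4,5,5-tetramethyl-1,3,2-dioxaborolane, CC(C)OB1OC(C)(C)C(C)(C)O1
Why: Bromine-lithium exchange is fast at −78 °C and the ortho OMOM group stabilises aryllithium 11 by chelation, so that electrophilic borylation with the isopropoxy pinacol borate should give the boronate without touching the chromene olefin.

Step 7
Reactants: 13 1-(2,4-dihydroxyphenyl)ethan-1-one
Product: 14 1-[2-hydroxy-4-(methoxymethoxy)phenyl]ethan-1-one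
Conditions: MOMCl, K2CO3, acetone, rt
Reagents that add atoms: chloromethyl methyl ether (MOMCl), COCCl
Why: Williamson etherification is selective for the 4-hydroxyl because the 2-hydroxyl is tied up in a hydrogen bond to the ketone and is much less nucleophilic.

Step 8
Reactants: 14 1-[2-hydroxy-4-(methoxymethoxy)phenyl]ethan-1-one
Product: 15 (E)-3-(dimethylamino)-1-[2-hydroxy-4-(methoxymethoxy)phenyl]prop-2-en-1-one
Conditions: DMF-DMA, toluene, 90 °C
Reagents that add atoms: N,N-dimethylformamide dimethyl acetal (DMF-DMA), COC(OC)N(C)C
Why: Condensation of the methyl ketone with the amide acetal (enaminone formation) should give the push-pull E-enaminone under thermodynamic control.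

Step 9
Reactants: 15 (E)-3-(dimethylamino)-1-[2-hydroxy-4-(methoxymethoxy)phenyl]prop-2-en-1-one
Product: 17 3-iodo-7-(methoxymethoxy)-4H-chromen-4-one, via aminochromanone 16 (not isolated)
Conditions: I2, CHCl3, rt
Reagents that add atoms: iodine, II
Why: In this iodine-mediated enaminone cyclisation, a standard entry to 3-iodochromones, iodine attacks the nucleophilic α-carbon of the enaminone, the phenol closes ring C by 6-exo-trig addition to the iminium carbon to give 16, and loss of dimethylamine gives the 3-iodochromone.

Step 10
Reactants: 12 2-[8-methoxy-5-(methoxymethoxy)-2,2-dimethyl-2H-chromen-6-yl]-4,4,5,5-tetramethyl-1,3,2-dioxaborolane; 17 3-iodo-7-(methoxymethoxy)-4H-chromen-4-one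
Product: 18 3-[8-methoxy-5-(methoxymethoxy)-2,2-dimethyl-2H-chromen-6-yl]-7-(methoxymethoxy)-4H-chromen-4-one
Conditions: Pd(dppf)Cl2 (5 mol %), aq. Na2CO3 (2 M), DME, 80 °C
Reagents that add atoms: none
Why: Suzuki–Miyaura coupling of the activated 3-iodochromone with the mono-ortho-substituted aryl boronate forms the ring C to ring B bond, and the dppf ligand with a mild carbonate base should limit protodeboronation and opening of the pyranone ring.

Step 11
Reactants: 18 3-[8-methoxy-5-(methoxymethoxy)-2,2-dimethyl-2H-chromen-6-yl]-7-(methoxymethoxy)-4H-chromen-4-one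
Product: 19 7-hydroxy-3-(5-hydroxy-8-methoxy-2,2-dimethyl-2H-chromen-6-yl)-4H-chromen-4-one
Conditions: HCl (aq., 3 M), MeOH, 40 °C
Reagents that add atoms: none
Why: Acid-catalysed acetal cleavage (MOM removal by methanolysis) should free both phenols under conditions that the 2,2-dimethylchromene and the isoflavone tolerate, giving the achiral target.

**Compound list**

1 | 2-bromo-5-hydroxy-4-methoxybenzaldehyde | COc1cc(Br)c(C=O)cc1O | starting material
2 | 2-bromo-4-methoxy-5-[(2-methylbut-3-yn-2-yl)oxy]benzaldehyde | COc1cc(Br)c(C=O)cc1OC(C)(C)C#C | intermediate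
3 | 2-bromo-4-methoxy-5-[(2-methylbut-3-yn-2-yl)oxy]phenyl formate (forms in the flask) | COc1cc(Br)c(OC=O)cc1OC(C)(C)C#C | intermediate
4 | 2-bromo-4-methoxy-5-[(2-methylbut-3-yn-2-yl)oxy]phenol | COc1cc(Br)c(O)cc1OC(C)(C)C#C | intermediate
5 | 6-bromo-2-(hydroxymethyl)-4-methoxy-3-[(2-methylbut-3-yn-2-yl)oxy]phenol (forms in the flask as its magnesium salt) | COc1cc(Br)c(O)c(CO)c1OC(C)(C)C#C | intermediate
6 | 3-bromo-2-hydroxy-5-methoxy-6-[(2-methylbut-3-yn-2-yl)oxy]benzaldehyde | COc1cc(Br)c(O)c(C=O)c1OC(C)(C)C#C | intermediate
7 | ruthenium vinylidene of 6 (forms in the flask; [Ru] stands for the CpRu fragment and its remaining ligands) | COc1cc(Br)c(O)c(C=O)c1OC(C)(C)C=C=[Ru] | intermediate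
8 | (6-bromo-5-hydroxy-8-methoxy-2,2-dimethyl-2H-chromen-3-yl)carbonyl ruthenium species (forms in the flask; [Ru] as in 7) | COc1cc(Br)c(O)c2C=C(C(=O)[Ru])C(C)(C)Oc12 | intermediate
9 | 6-bromo-8-methoxy-2,2-dimethyl-2H-chromen-5-ol | COc1cc(Br)c(O)c2C=CC(C)(C)Oc12 | intermediate
10 | 6-bromo-8-methoxy-5-(methoxymethoxy)-2,2-dimethyl-2H-chromene | COCOc1c(Br)cc(OC)c2OC(C)(C)C=Cc12 | intermediate
11 | [8-methoxy-5-(methoxymethoxy)-2,2-dimethyl-2H-chromen-6-yl]lithium (forms in the flask) | COCOc1c([Li])cc(OC)c2OC(C)(C)C=Cc12 | intermediate
12 | 2-[8-methoxy-5-(methoxymethoxy)-2,2-dimethyl-2H-chromen-6-yl]-4,4,5,5-tetramethyl-1,3,2-dioxaborolane | COCOc1c(B3OC(C)(C)C(C)(C)O3)cc(OC)c2OC(C)(C)C=Cc12 | intermediate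
13 | 1-(2,4-dihydroxyphenyl)ethan-1-one | CC(=O)c1ccc(O)cc1O | starting material
14 | 1-[2-hydroxy-4-(methoxymethoxy)phenyl]ethan-1-one | COCOc1ccc(C(C)=O)c(O)c1 | intermediate
15 | (E)-3-(dimethylamino)-1-[2-hydroxy-4-(methoxymethoxy)phenyl]prop-2-en-1-one | COCOc1ccc(C(=O)/C=C/N(C)C)c(O)c1 | intermediate
16 | 2-(dimethylamino)-3-iodo-7-(methoxymethoxy)-2,3-dihydro-4H-chromen-4-one (forms in the flask; transient, racemic mixture of diastereomers) | COCOc1ccc2C(=O)C(I)C(N(C)C)Oc2c1 | intermediate
17 | 3-iodo-7-(methoxymethoxy)-4H-chromen-4-one | COCOc1ccc2c(c1)occ(I)c2=O | intermediate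
18 | 3-[8-methoxy-5-(methoxymethoxy)-2,2-dimethyl-2H-chromen-6-yl]-7-(methoxymethoxy)-4H-chromen-4-one | COCOc1ccc2c(c1)occ(-c1cc(OC)c3OC(C)(C)C=Cc3c1OCOC)c2=O | intermediate
19 | 7-hydroxy-3-(5-hydroxy-8-methoxy-2,2-dimethyl-2H-chromen-6-yl)-4H-chromen-4-one | COc1cc(-c2coc3cc(O)ccc3c2=O)c(O)c2c1OC(C)(C)C=C2 | target

**Step count and risks**

Total step count: 11. Longest linear sequence: 8 steps (steps 1, 2, 3, 4, 5, 6, 10 and 11, from compound 1); steps 7 to 9 build the second fragment.

The three steps most likely to fail:

First, step 4 (the step labelled as a proposed new method). The vinylidene may lose the aryloxide from the propargylic carbon before acetic acid adds, which would release the phenol and send the metal down an allenylidene path. The catalyst may also be sequestered by η6-binding to the electron-rich arene or by the CO set free, or the sequence may stop before decarbonylation. The fallback uses known chemistry and forms the same C3=C4 bond. It sets out from 6: semihydrogenation of the alkyne (H2, Pd/CaCO3 poisoned with Pb(OAc)2, quinoline, EtOAc, rt) should give 3-bromo-2-hydroxy-5-methoxy-6-[(2-methylbut-3-en-2-yl)oxy]benzaldehyde F1. Wittig methylenation with excess Ph3P=CH2 (from methyltriphenylphosphonium bromide and KOtBu, THF, 0 °C to rt; the phenol consumes one equivalent) should give 6-bromo-2-ethenyl-4-methoxy-3-[(2-methylbut-3-en-2-yl)oxy]phenol F2. Ring-closing olefin metathesis with the second-generation Grubbs catalyst (H2IMes)(PCy3)Cl2Ru=CHPh (CH2Cl2, 40 °C) should then close ring D with loss of ethene. The fallback comes back to the route at 9.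

Second, step 3. Attack of formaldehyde at the crowded carbon between the hydroxyl and the tertiary ether may be slow, so that condensation of 5 with unreacted phenoxide (diarylmethane formation) or incomplete in-flask oxidation takes over. The fallback sets out from 4 and replaces the magnesium-mediated one-pot process by a boron-templated sequence. PhB(OH)2 and paraformaldehyde (propionic acid cat., toluene, 85 °C, removal of water) should give 8-bromo-6-methoxy-5-[(2-methylbut-3-yn-2-yl)oxy]-2-phenyl-4H-1,3,2-benzodioxaborinine F3. Transesterification with propane-1,3-diol should release salicyl alcohol 5, here isolated, and MnO2 in CH2Cl2 should oxidise the benzylic alcohol. The fallback comes back to the route at 6.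

Third, step 10. The electron-rich ortho-alkoxy boronate may undergo protodeboronation faster than transmetalation, and aqueous base may open the pyranone ring of 17. The fallback sets out from 10 and avoids both boron and base. Bromine-lithium exchange as in step 6 gives 11, and transmetalation with ZnCl2 (THF, −78 °C to rt) should give chloro[8-methoxy-5-(methoxymethoxy)-2,2-dimethyl-2H-chromen-6-yl]zinc F4. Negishi coupling of F4 with 17 (Pd(PPh3)4, THF, 50 °C) should form the same biaryl bond. The fallback comes back to the route at 18.

Further compounds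
F1 | step 4 | 3-bromo-2-hydroxy-5-methoxy-6-[(2-methylbut-3-en-2-yl)oxy]benzaldehyde | COc1cc(Br)c(O)c(C=O)c1OC(C)(C)C=C
F2 | step 4 | 6-bromo-2-ethenyl-4-methoxy-3-[(2-methylbut-3-en-2-yl)oxy]phenol | COc1cc(Br)c(O)c(C=C)c1OC(C)(C)C=C
F3 | step 3 | 8-bromo-6-methoxy-5-[(2-methylbut-3-yn-2-yl)oxy]-2-phenyl-4H-1,3,2-benzodioxaborinine | COc1cc(Br)c2OB(c3ccccc3)OCc2c1OC(C)(C)C#C
F4 | step 10 | chloro[8-methoxy-5-(methoxymethoxy)-2,2-dimethyl-2H-chromen-6-yl]zinc | COCOc1c([Zn]Cl)cc(OC)c2OC(C)(C)C=Cc12
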